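## Analysis of the target

Numbering used throughout: chain carbons C1 (ester C=O) to C16 (styrene CH bearing phenyl); ring O1 sits on C6 and O2 on C3, so the ring is O1–O2–C3–C4–C5–C6.

- The target is a 1,2-dioxan-3-ol, a cyclic peroxyhemiketal. C3 carries OH and the C2–C1 acetate arm, C4 is a methyl-bearing methine, C5 a methylene, and C6 a fully substituted carbon bearing O1, a methyl group and the C7–C16 chain. That chain has a methyl-bearing stereocentre at C8 and ends in a (Z)-styrene (C15=C16).
- The configuration is 3S,4R,6S,8R. In the chair, C3–OH is axial (anomeric to O2), while the acetate arm, the C4 methyl and the C6 side chain are equatorial and the C6 methyl is axial. The C4 methyl is therefore trans to the C6 methyl. Drawn as a zigzag, the methyls at C4, C6 and C8 are all syn and O1 is anti to them.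
- C3 is not a fixed centre: through ring–chain tautomerism with the open γ-hydroperoxy β-keto ester it settles at the thermodynamic anomer. Only C4, C6 and C8 have to be set.
- The hard centre is C6, a tertiary C–O–O carbon whose two exocyclic carbon substituents (CH3 and CH2R) are sterically almost alike. Steric substrate control from C4 or C8 and thermodynamic equilibration both fail to tell them apart, and an oxygen nucleophile captured by a free C6 radical or cation should give both epimers.
- Sensitive groups: the O–O bond (reductants, phosphines, low-valent metals, hydrogenation); the β-peroxy ester (base at C2–H expels the peroxide); the Z-styrene (ozone, hydrogen-atom-transfer catalysts, hydrogenation, strong acid); and C4, which is α to a ketone in the open form.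
- The feature that invites the strategy: both carbons on the O1–O2 bridge are at, or one methyl group short of, the ketone level. Remove the C6–CH3 bond and C3 and C6 become the carbonyl carbons of a 1,4-diketone (C3–C4–C5–C6). Its double peroxyketal with one O–O unit is a bridged ozonide, a 2,3,7-trioxabicyclo[2.2.1]heptane.

## Retrosynthetic reasoning

**17 ⇒ 15 (C6–CH3 bond).** The C6–CH3 bond is cut, and the C3–OH is read as the remnant of an ether bridge from C3 to C6. This is the one bond at C6 whose formation can be controlled stereoelectronically rather than sterically: a methyl nucleophile enters a six-membered cyclic peroxycarbenium ion along the axial trajectory. Cutting a C6–O bond instead would require a reagent to distinguish CH3 from CH2R. The gain is that one operation sets C6, frees the hemiketal and delivers the target. The forward reaction must ionise the C6–O(bridge) bond and not the C3–O(bridge) or O–O bond, and must deliver methyl trans to the C4 methyl.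

**15 ⇒ 13 (all C–O bonds at C3 and C6).** C3–O2, C6–O1 and both bonds of the ether bridge are cut. This leaves the acyclic 1,4-diketone 13, one peroxide unit from the reagent, and loss of one carbonyl oxygen. The whole ring system then comes from an acyclic precursor that carries only the C4 and C8 stereocentres. The bridgeheads are coupled to each other and are under thermodynamic control.

**13 ⇒ 11 ⇒ 10 (C2–C3 bond).** The β-keto ester is made by acylating a malonate half-ester unit with acid 11, which comes from ester 10 by hydrolysis. It is made late, directly before the peroxidation, because a β-keto ester next to a 1,4-diketone is prone to intramolecular Knoevenagel condensation.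

**10 ⇒ 7 + 8 (C5–C6 bond).** The ketone is formed by acyl–alkyl coupling of thioester 7 with organozinc 9, made from bromo ester 8. The cut is convergent, each fragment brings one stereocentre, and C6 arrives at the ketone oxidation level without protecting groups. C4 comes from the chiral pool.

**7 ⇒ 6 ⇒ 4 ⇒ 3 ⇒ 1 + 2 (C8–CH3, then the chain).** The C8 methyl is cut back to enethioate 6 (catalytic asymmetric conjugate addition). 6 comes from alcohol 4 by oxidation to aldehyde 5 and olefination. The Z-alkene of 4 comes from alkyne 3, and 3 from 1 and 2 by aryl–alkyne coupling. The Z-olefin is made first because the peroxide would not survive a hydrogenation.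

## Alternatives that were turned down

**Alternative 1:** the textbook route, cutting C6–O1 and C3–O2.
- Forward key step: Isayama–Mukaiyama hydroperoxysilylation (Co(II) β-diketonate, O2, Et3SiH) of the 1,1-disubstituted alkene A1 gives the tertiary silyl peroxide A2. Desilylation then lets the OOH group close on the C3 ketone.
- Why turned down: C6 is formed by O2 capture at a free, acyclic tertiary radical. Its two faces differ only through CH3 versus CH2R and the remote C4 and C8 centres, so both C6 epimers are expected and the hardest centre is left to chromatography. The Z-styrene is also a possible hydrogen-atom acceptor.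
- It is short and well precedented, so it is kept as the fallback for the key step.

**Alternative 2:** a skeletal ring expansion, cutting C6–O1 and C3–O2 after making a C3–C6 bond.
- Forward key step: cobalt-catalysed aerobic ring expansion of cyclobutanol A3. The alkoxy radical undergoes β-scission of C3–C6 toward the more substituted carbon, the C6 radical captures O2, and the peroxy unit closes on the new C3 ketone.
- Why turned down: C6 passes through the same planar acyclic radical, so there is no control where it is needed. A tetrasubstituted cyclobutanol with three stereocentres, two of which are destroyed in the step, also costs more steps than the acyclic diketone 13.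

**Alternative 3:** stereospecific substitution at C6.
- Forward key step: H2O2 adds to the C3 ketone of epoxide A4, and the perhydrate OOH opens the epoxide 6-exo at the tertiary carbon with inversion. This gives dioxanol A5 with CH2OH at C6, which must then be reduced to CH3.
- Why turned down: A4 needs an enantioselective epoxidation of a 1,1-disubstituted alkene whose two arms are both CH2CH(CH3)R, which no catalyst can distinguish. The later deoxygenation is at a neopentyl carbon next to the O–O bond: a radical there collapses to an oxirane and hydride displacement is slow. At least three extra steps on the peroxide would be needed.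

Key step: step 9

Assumption: 1, 2 and 8 are taken as commercial. The C3 hemiketal is taken as the thermodynamic anomer that forms by ring–chain equilibration, so it is not set kinetically.

## Route

Step 1
Reactants: 1 iodobenzene; 2 non-8-yn-1-ol
Product: 3 9-phenylnon-8-yn-1-ol
Conditions: PdCl2(PPh3)2 (2 mol%), CuI (4 mol%), Et3N, THF, rt
Reagents that add atoms: none
Why: Sonogashira coupling of an aryl iodide with a terminal alkyne; the free hydroxyl is tolerated and no stereocentre is involved.

Step 2
Reactants: 3 9-phenylnon-8-yn-1-ol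
Product: 4 (Z)-9-phenylnon-8-en-1-ol
Conditions: H2 (1 atm), Lindlar catalyst, quinoline, EtOAc, rt
Reagents that add atoms: none
Why: Lindlar semihydrogenation adds H2 syn on the poisoned palladium surface and should give the Z-styrene; quinoline and monitored uptake limit over-reduction.

Step 3
Reactants: 4 (Z)-9-phenylnon-8-en-1-ol
Product: 6 S-ethyl (2E,10Z)-11-phenylundeca-2,10-dienethioate, via aldehyde 5 (not isolated)
Conditions: DMP, CH2Cl2, 0 °C → rt; then Ph3P=CHCOSEt (excess), rt
Reagents that add atoms: S-ethyl 2-(triphenylphosphoranylidene)ethanethioate, CCSC(=O)C=P(c1ccccc1)(c1ccccc1)c1ccccc1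
Why: Dess–Martin oxidation followed in the same flask by a Wittig reaction; the stabilised ylide should give the E-enethioate and leaves the Z-styrene untouched.

Step 4
Reactants: 6 S-ethyl (2E,10Z)-11-phenylundeca-2,10-dienethioate
Product: 7 S-ethyl (3R,10Z)-3-methyl-11-phenylundec-10-enethioate
Conditions: MeMgBr, CuBr·SMe2 (1 mol%), Josiphos SL-J001 (1.2 mol%, enantiomer chosen for 3R), t-BuOMe, −75 °C; 1 M HCl
Reagents that add atoms: methylmagnesium bromide, C[Mg]Br
Why: Copper/ferrocenyl-diphosphine-catalysed asymmetric conjugate addition of a Grignard reagent to an α,β-unsaturated thioester. The ligand enantiomer is chosen to deliver methyl to the face that gives 3R; this sets C8 of the target.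

Step 5
Reactants: 7 S-ethyl (3R,10Z)-3-methyl-11-phenylundec-10-enethioate; 8 methyl (S)-3-bromo-2-methylpropanoate
Product: 10 methyl (2R,6R,13Z)-2,6-dimethyl-4-oxo-14-phenyltetradec-13-enoate, via organozinc bromide 9 (not isolated)
Conditions: 8, Zn dust (activated), LiCl, THF, 40 °C; then 7, PdCl2(PPh3)2 (5 mol%), toluene–THF, rt; 1 M HCl
Reagents that add atoms: zinc, [Zn] (in intermediate 9 only)
Why: Zinc insertion gives the ester homoenolate 9 without touching its α-stereocentre, and Fukuyama coupling with thioester 7 forms the C5–C6 ketone without over-addition. C4 comes from the chiral pool; its descriptor changes from S to R only because the CIP priorities change.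

Step 6
Reactants: 10 methyl (2R,6R,13Z)-2,6-dimethyl-4-oxo-14-phenyltetradec-13-enoate
Product: 11 (2R,6R,13Z)-2,6-dimethyl-4-oxo-14-phenyltetradec-13-enoic acid
Conditions: LiOH, THF–H2O, 0 °C; then 1 M HCl
Reagents that add atoms: lithium hydroxide, [Li+].[OH-]
Why: Ester saponification at low temperature; the C2 hydrogen is α only to the carboxylate, so epimerisation should be slow.

Step 7
Reactants: 11 (2R,6R,13Z)-2,6-dimethyl-4-oxo-14-phenyltetradec-13-enoic acid
Product: 13 methyl (4R,8R,15Z)-4,8-dimethyl-3,6-dioxo-16-phenylhexadec-15-enoate, via acyl imidazolide 12 (not isolated)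
Conditions: CDI, THF, rt; then KO2CCH2CO2Me, MgCl2, Et3N, MeCN–THF, rt; 1 M HCl
Reagents that add atoms: potassium methyl malonate, COC(=O)CC(=O)[O-].[K+]; 1,1'-carbonyldiimidazole, O=C(n1ccnc1)n1ccnc1 (imidazolyl group in intermediate 12 only)
Why: Masamune–Brooks homologation: the magnesium malonate is C-acylated by the acyl imidazolide and loses CO2 to give the β-keto ester under nearly neutral conditions. 13 is used at once and kept away from base.

Step 8
Reactants: 13 methyl (4R,8R,15Z)-4,8-dimethyl-3,6-dioxo-16-phenylhexadec-15-enoate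
Product: 15 methyl 2-[(1S,4R,6R)-6-methyl-4-[(2R,9Z)-2-methyl-10-phenyldec-9-en-1-yl]-2,3,7-trioxabicyclo[2.2.1]heptan-1-yl]acetate (bicyclic locants; chain C4 methyl exo, syn to the ether bridge), via dioxanediol 14 (not isolated)
Conditions: H2O2 (ethereal, 1.3 equiv), BF3·OEt2 (20 mol%), Et2O, 0 → 20 °C
Reagents that add atoms: hydrogen peroxide, OO
Why: Acid-catalysed double peroxyketalisation, the ozone-free ozonide synthesis from diketones: H2O2 adds to the more electrophilic C6 ketone, the hydroperoxide closes on C3 to the 1,2-dioxane-3,6-diol 14, and the cis-diol loses water across the ring. The two bridgeheads are coupled and form reversibly, so the isomer with the C4 methyl exo should prevail. H2O2 is kept near one equivalent to avoid geminal bis-hydroperoxides.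

Step 9
Reactants: 15 methyl 2-[(1S,4R,6R)-6-methyl-4-[(2R,9Z)-2-methyl-10-phenyldec-9-en-1-yl]-2,3,7-trioxabicyclo[2.2.1]heptan-1-yl]acetate
Product: 17 methyl 2-[(3S,4R,6S)-3-hydroxy-4,6-dimethyl-6-[(2R,9Z)-2-methyl-10-phenyldec-9-en-1-yl]-1,2-dioxan-3-yl]acetate, via silyl peroxyketal 16 (not isolated)
Conditions: Me3Al (3 equiv), then TMSOTf (1.2 equiv), CH2Cl2, −78 °C; aq. Rochelle salt; then AcOH–THF–H2O, 0 °C
Reagents that add atoms: trimethylaluminium, C[Al](C)C; trimethylsilyl triflate, C[Si](C)(C)OS(=O)(=O)C(F)(F)F (Me3Si group in intermediate 16 only)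
Why: Proposed new method: TMSOTf silylates the most basic oxygen of 15, the ether bridge; the C6–O(bridge) bond ionises to the six-membered peroxycarbenium ion C6=O1(+) and Me3Al transfers methyl to C6, the closest known reaction types being the Lewis-acid ionisation of 1,2,4-trioxolanes and 3-alkoxy-1,2-dioxanes to peroxycarbenium ions that are trapped by allylsilanes or silyl enol ethers with the O–O bond intact, and the Me3Al/TMSOTf C-methylation of cyclic oxocarbenium ions. No ring is closed: the step opens the oxolane and 1,2,4-trioxolane rings of the bicycle and leaves the 1,2-dioxane. C6 is the only new stereocentre: in the half-chair cation with the C4 methyl pseudo-equatorial and the C3 silyloxy group pseudo-axial, methyl enters along the axial trajectory that leads to a chair, anti to the departed bridge oxygen and trans to the C4 methyl, which is 6S (C6 methyl axial, side chain equatorial). The same face is attacked whether the opening is SN1-like or an SN2-like inversion of the exo-methyl ozonide, and any endo-methyl ozonide should converge on it through the free cation. C3 keeps the bridge oxygen as a silyl ether, so no metal hemiketalate forms that could open to a metal alkylperoxide; mild acid then frees the hemiketal, which settles by ring–chain tautomerism in the anomeric 3S form. The step needs C–O over O–O activation (low temperature, nucleophile present before the Lewis acid) and C6 over C3 ionisation (a cation at C3 would sit β to the ester).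

## Compound list

1 | iodobenzene | Ic1ccccc1 | starting material
2 | non-8-yn-1-ol | OCCCCCCCC#C | starting material
3 | 9-phenylnon-8-yn-1-ol | OCCCCCCCC#Cc1ccccc1 | intermediate
4 | (Z)-9-phenylnon-8-en-1-ol | OCCCCCCC/C=C\c1ccccc1 | intermediate
5 | (Z)-9-phenylnon-8-enal | O=CCCCCCC/C=C\c1ccccc1 | intermediate
6 | S-ethyl (2E,10Z)-11-phenylundeca-2,10-dienethioate | CCSC(=O)/C=C/CCCCCC/C=C\c1ccccc1 | intermediate
7 | S-ethyl (3R,10Z)-3-methyl-11-phenylundec-10-enethioate | CCSC(=O)C[C@H](C)CCCCCC/C=C\c1ccccc1 | intermediate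
8 | methyl (S)-3-bromo-2-methylpropanoate | COC(=O)[C@H](C)CBr | starting material
9 | [(2S)-3-methoxy-2-methyl-3-oxopropyl]zinc bromide | COC(=O)[C@H](C)C[Zn]Br | intermediate
10 | methyl (2R,6R,13Z)-2,6-dimethyl-4-oxo-14-phenyltetradec-13-enoate | COC(=O)[C@H](C)CC(=O)C[C@H](C)CCCCCC/C=C\c1ccccc1 | intermediate
11 | (2R,6R,13Z)-2,6-dimethyl-4-oxo-14-phenyltetradec-13-enoic acid | OC(=O)[C@H](C)CC(=O)C[C@H](C)CCCCCC/C=C\c1ccccc1 | intermediate
12 | (2R,6R,13Z)-1-(imidazol-1-yl)-2,6-dimethyl-14-phenyltetradec-13-ene-1,4-dione | O=C(n1ccnc1)[C@H](C)CC(=O)C[C@H](C)CCCCCC/C=C\c1ccccc1 | intermediate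
13 | methyl (4R,8R,15Z)-4,8-dimethyl-3,6-dioxo-16-phenylhexadec-15-enoate | COC(=O)CC(=O)[C@H](C)CC(=O)C[C@H](C)CCCCCC/C=C\c1ccccc1 | intermediate
14 | methyl 2-[(3S,4R,6R)-3,6-dihydroxy-4-methyl-6-[(2R,9Z)-2-methyl-10-phenyldec-9-en-1-yl]-1,2-dioxan-3-yl]acetate (cis-diol; the hemiketal epimers equilibrate) | COC(=O)C[C@]1(O)OO[C@@](C[C@H](C)CCCCCC/C=C\c2ccccc2)(O)C[C@H]1C | intermediate
15 | methyl 2-[(1S,4R,6R)-6-methyl-4-[(2R,9Z)-2-methyl-10-phenyldec-9-en-1-yl]-2,3,7-trioxabicyclo[2.2.1]heptan-1-yl]acetate | COC(=O)C[C@@]12OO[C@@](O1)(C[C@H]2C)C[C@H](C)CCCCCC/C=C\c3ccccc3 | intermediate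
16 | methyl 2-[(3R,4R,6S)-4,6-dimethyl-6-[(2R,9Z)-2-methyl-10-phenyldec-9-en-1-yl]-3-(trimethylsilyloxy)-1,2-dioxan-3-yl]acetate | COC(=O)C[C@]1(O[Si](C)(C)C)OO[C@@](C)(C[C@H](C)CCCCCC/C=C\c2ccccc2)C[C@H]1C | intermediate
17 | methyl 2-[(3S,4R,6S)-3-hydroxy-4,6-dimethyl-6-[(2R,9Z)-2-methyl-10-phenyldec-9-en-1-yl]-1,2-dioxan-3-yl]acetate | COC(=O)C[C@]1(O)OO[C@@](C)(C[C@H](C)CCCCCC/C=C\c2ccccc2)C[C@H]1C | target

## Step count and least certain steps

Total: 9 steps. Longest linear sequence: 9 steps (1 and 2 to 17); 8 enters in step 5 without prior steps.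

**Step 9 (key step, proposed new method).**
- What may go wrong: reduction of the O–O bond by the aluminium reagent, or Lewis-acid-induced O–O heterolysis with fragmentation, instead of C6–O ionisation. Ionisation at C3 would put methyl on the wrong carbon. Facial selectivity would erode if the endo-methyl ozonide opens by direct displacement rather than through the free cation.
- Fallback (known chemistry only), from 10 back to 17:
  - Takai–Lombardo methylenation (Zn, CH2Br2, TiCl4) of the C6 ketone of 10 gives methyl (2R,6R,13Z)-2,6-dimethyl-4-methylidene-14-phenyltetradec-13-enoate F1.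
  - Saponification gives (2R,6R,13Z)-2,6-dimethyl-4-methylidene-14-phenyltetradec-13-enoic acid F2.
  - Masamune–Brooks homologation gives methyl (4R,8R,15Z)-4,8-dimethyl-6-methylidene-3-oxo-16-phenylhexadec-15-enoate F3 (identical with A1).
  - Isayama–Mukaiyama hydroperoxysilylation (Co(thd)2, O2, Et3SiH) gives methyl (4R,6RS,8R,15Z)-4,6,8-trimethyl-3-oxo-16-phenyl-6-(triethylsilylperoxy)hexadec-15-enoate F4 (identical with A2) as both C6 epimers.
  - Aqueous HCl in THF removes the silyl group and the freed OOH closes on the C3 ketone. This gives 17 and its C6 epimer, methyl 2-[(3S,4R,6R)-3-hydroxy-4,6-dimethyl-6-[(2R,9Z)-2-methyl-10-phenyldec-9-en-1-yl]-1,2-dioxan-3-yl]acetate F5. The two are diastereomers and are separated by chromatography.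

**Step 8.**
- What may go wrong: over-addition of peroxide to geminal bis-hydroperoxides; attack of a C3 hydroperoxide on the ester; Baeyer–Villiger-type migration; acid-induced enolisation at C4 or isomerisation of the styrene; incomplete exo/endo equilibration.
- Fallback, from 13 back to 17:
  - Peroxyketalisation in methanol (H2O2, MeOH, HC(OMe)3, CSA) gives the monocyclic bis(methyl peroxyketal) methyl 2-[(3S,4R,6S)-3,6-dimethoxy-4-methyl-6-[(2R,9Z)-2-methyl-10-phenyldec-9-en-1-yl]-1,2-dioxan-3-yl]acetate F6.
  - F6 enters the methylation of step 9 with loss of the C6 methoxy group and gives methyl 2-[(3S,4R,6S)-3-methoxy-4,6-dimethyl-6-[(2R,9Z)-2-methyl-10-phenyldec-9-en-1-yl]-1,2-dioxan-3-yl]acetate F7. This still relies on the proposed methylation.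
  - Aqueous acid hydrolysis of the C3 methyl peroxyketal of F7 gives 17.

**Step 7.**
- What may go wrong: intramolecular Knoevenagel condensation of the magnesium enolate at C2 onto the C6 ketone, giving a cyclopentenone; partial epimerisation at C4 through the acyl imidazolide.
- Fallback, from 10 back to 13, with C6 masked while base is present:
  - Ketalisation (1,2-bis(trimethylsilyloxy)ethane, cat. TMSOTf) gives methyl (2R)-2-methyl-3-[2-[(2R,9Z)-2-methyl-10-phenyldec-9-en-1-yl]-1,3-dioxolan-2-yl]propanoate F8.
  - Saponification gives (2R)-2-methyl-3-[2-[(2R,9Z)-2-methyl-10-phenyldec-9-en-1-yl]-1,3-dioxolan-2-yl]propanoic acid F9.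
  - Masamune–Brooks homologation gives methyl (4R)-4-methyl-5-[2-[(2R,9Z)-2-methyl-10-phenyldec-9-en-1-yl]-1,3-dioxolan-2-yl]-3-oxopentanoate F10.
  - PPTS in wet acetone frees the ketone and gives 13 under acidic conditions only.

**Step 5.**
- What may go wrong: slow or incomplete zinc insertion into the primary bromide, protonation or homocoupling of 9, and palladium-hydride-mediated Z→E isomerisation of the styrene.
- Fallback, from 7 back to 11:
  - MeNH(OMe)·HCl with i-PrMgCl converts 7 into (3R,10Z)-N-methoxy-N,3-dimethyl-11-phenylundec-10-enamide F11.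
  - Commercial (S)-3-bromo-2-methylpropan-1-ol is silylated to (S)-(3-bromo-2-methylpropoxy)(tert-butyl)dimethylsilane F12 and converted with magnesium into the Grignard reagent [(2S)-3-(tert-butyldimethylsilyloxy)-2-methylpropyl]magnesium bromide F13.
  - Addition of F13 to F11 gives (2R,6R,13Z)-1-(tert-butyldimethylsilyloxy)-2,6-dimethyl-14-phenyltetradec-13-en-4-one F14.
  - TBAF gives (2R,6R,13Z)-1-hydroxy-2,6-dimethyl-14-phenyltetradec-13-en-4-one F15.
  - TEMPO/PhI(OAc)2 in aqueous acetonitrile oxidises the primary alcohol of F15 to the acid 11.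

## Further compounds

F1 | step 9 | methyl (2R,6R,13Z)-2,6-dimethyl-4-methylidene-14-phenyltetradec-13-enoate | COC(=O)[C@H](C)CC(=C)C[C@H](C)CCCCCC/C=C\c1ccccc1
F2 | step 9 | (2R,6R,13Z)-2,6-dimethyl-4-methylidene-14-phenyltetradec-13-enoic acid | OC(=O)[C@H](C)CC(=C)C[C@H](C)CCCCCC/C=C\c1ccccc1
F3 | step 9 | methyl (4R,8R,15Z)-4,8-dimethyl-6-methylidene-3-oxo-16-phenylhexadec-15-enoate | COC(=O)CC(=O)[C@H](C)CC(=C)C[C@H](C)CCCCCC/C=C\c1ccccc1
F4 | step 9 | methyl (4R,6RS,8R,15Z)-4,6,8-trimethyl-3-oxo-16-phenyl-6-(triethylsilylperoxy)hexadec-15-enoate | COC(=O)CC(=O)[C@H](C)CC(C)(OO[Si](CC)(CC)CC)C[C@H](C)CCCCCC/C=C\c1ccccc1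
F5 | step 9 | methyl 2-[(3S,4R,6R)-3-hydroxy-4,6-dimethyl-6-[(2R,9Z)-2-methyl-10-phenyldec-9-en-1-yl]-1,2-dioxan-3-yl]acetate | COC(=O)C[C@]1(O)OO[C@](C)(C[C@H](C)CCCCCC/C=C\c2ccccc2)C[C@H]1C
F6 | step 8 | methyl 2-[(3S,4R,6S)-3,6-dimethoxy-4-methyl-6-[(2R,9Z)-2-methyl-10-phenyldec-9-en-1-yl]-1,2-dioxan-3-yl]acetate | COC(=O)C[C@]1(OC)OO[C@@](OC)(C[C@H](C)CCCCCC/C=C\c2ccccc2)C[C@H]1C
F7 | step 8 | methyl 2-[(3S,4R,6S)-3-methoxy-4,6-dimethyl-6-[(2R,9Z)-2-methyl-10-phenyldec-9-en-1-yl]-1,2-dioxan-3-yl]acetate | COC(=O)C[C@]1(OC)OO[C@@](C)(C[C@H](C)CCCCCC/C=C\c2ccccc2)C[C@H]1C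
F8 | step 7 | methyl (2R)-2-methyl-3-[2-[(2R,9Z)-2-methyl-10-phenyldec-9-en-1-yl]-1,3-dioxolan-2-yl]propanoate | COC(=O)[C@H](C)CC1(OCCO1)C[C@H](C)CCCCCC/C=C\c2ccccc2
F9 | step 7 | (2R)-2-methyl-3-[2-[(2R,9Z)-2-methyl-10-phenyldec-9-en-1-yl]-1,3-dioxolan-2-yl]propanoic acid | OC(=O)[C@H](C)CC1(OCCO1)C[C@H](C)CCCCCC/C=C\c2ccccc2
F10 | step 7 | methyl (4R)-4-methyl-5-[2-[(2R,9Z)-2-methyl-10-phenyldec-9-en-1-yl]-1,3-dioxolan-2-yl]-3-oxopentanoate | COC(=O)CC(=O)[C@H](C)CC1(OCCO1)C[C@H](C)CCCCCC/C=C\c2ccccc2
F11 | step 5 | (3R,10Z)-N-methoxy-N,3-dimethyl-11-phenylundec-10-enamide | CON(C)C(=O)C[C@H](C)CCCCCC/C=C\c1ccccc1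
F12 | step 5 | (S)-(3-bromo-2-methylpropoxy)(tert-butyl)dimethylsilane | CC(C)(C)[Si](C)(C)OC[C@H](C)CBr
F13 | step 5 | [(2S)-3-(tert-butyldimethylsilyloxy)-2-methylpropyl]magnesium bromide | CC(C)(C)[Si](C)(C)OC[C@H](C)C[Mg]Br
F14 | step 5 | (2R,6R,13Z)-1-(tert-butyldimethylsilyloxy)-2,6-dimethyl-14-phenyltetradec-13-en-4-one | CC(C)(C)[Si](C)(C)OC[C@H](C)CC(=O)C[C@H](C)CCCCCC/C=C\c1ccccc1
F15 | step 5 | (2R,6R,13Z)-1-hydroxy-2,6-dimethyl-14-phenyltetradec-13-en-4-one | OC[C@H](C)CC(=O)C[C@H](C)CCCCCC/C=C\c1ccccc1
A1 | alternative 1 | methyl (4R,8R,15Z)-4,8-dimethyl-6-methylidene-3-oxo-16-phenylhexadec-15-enoate | COC(=O)CC(=O)[C@H](C)CC(=C)C[C@H](C)CCCCCC/C=C\c1ccccc1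
A2 | alternative 1 | methyl (4R,6RS,8R,15Z)-4,6,8-trimethyl-3-oxo-16-phenyl-6-(triethylsilylperoxy)hexadec-15-enoate | COC(=O)CC(=O)[C@H](C)CC(C)(OO[Si](CC)(CC)CC)C[C@H](C)CCCCCC/C=C\c1ccccc1
A3 | alternative 2 | methyl 2-[(2R)-1-hydroxy-2,4-dimethyl-4-[(2R,9Z)-2-methyl-10-phenyldec-9-en-1-yl]cyclobutyl]acetate (ring C1 and C4 unspecified) | COC(=O)CC1(O)[C@H](C)CC1(C)C[C@H](C)CCCCCC/C=C\c2ccccc2
A4 | alternative 3 | methyl (4R)-4-methyl-5-[(2R)-2-[(2R,9Z)-2-methyl-10-phenyldec-9-en-1-yl]oxiran-2-yl]-3-oxopentanoate | COC(=O)CC(=O)[C@H](C)C[C@@]1(CO1)C[C@H](C)CCCCCC/C=C\c2ccccc2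
A5 | alternative 3 | methyl 2-[(3S,4R,6S)-3-hydroxy-6-(hydroxymethyl)-4-methyl-6-[(2R,9Z)-2-methyl-10-phenyldec-9-en-1-yl]-1,2-dioxan-3-yl]acetate | COC(=O)C[C@]1(O)OO[C@@](CO)(C[C@H](C)CCCCCC/C=C\c2ccccc2)C[C@H]1C
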